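**Retrosynthetic overview**

1. Numbering is that of hydroazulene: five-membered ring C1, C2, C3 (isopropyl), C3a (OH), C8a (methyl); seven-membered ring C3a, C4, C5, C6 (methyl carbinol), C7 (anisate), C8, C8a; β is the face of the C3 isopropyl group. The strategy rests on the oxygens at C3a and C6 lying 1,4 across the seven-membered ring, with C7 oxygenated next to C6 and the C3a hydroxyl cis to both the isopropyl and the angular methyl. This is the imprint of an oxygen-bridged (5+2) adduct whose bridge oxygen stays on C3a.
2. Disconnections: anisate and C7–OH (directed reduction), then C6–OH (α-face Rubottom oxidation of the C6=C7 enolate released when the C6–O bridge bond is cut reductively), then C8a methyl (exo cuprate addition), then 3-oxidopyrylium (5+2) cycloaddition forming C3a–C4 and C5–C6.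
3. The two-carbon partner is tert-butyl acrylate rather than a sulfonyl alkene. Acceptor alkenes place their substituted carbon on C4, next to C3a, so a group there must leave without a C4 carbanion β to the C3a–O bond. The ester leaves by radical decarboxylation, and regio- and endo/exo isomers then converge.
4. The ylide precursor is the acetoxypyranone from Achmatowicz oxidation of a cyclopentane-fused furfuryl alcohol. Its single stereocentre (C3) comes from CuH conjugate reduction of 3-isopropylcyclopent-2-enone; the furan is built through acyloin, butenolide and iBu2AlH reduction.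
5. Ring order: cyclopentane (present from the start), furan, pyranone, then the seven-membered carbocycle in the key step.

Key step: step 9

Remark: (S)-p-tol-BINAP is written in step 2 on the assumption that it directs hydride to the enone face giving the (3R)-enol silane; if the sense of induction is the opposite, the (R)-ligand is used and nothing else changes.

**Route**

Step 1
Reactants: 1 3-ethoxycyclopent-2-en-1-one
Product: 3 3-isopropylcyclopent-2-en-1-one, via chloromagnesium alkoxide adduct 2 (not isolated)
Conditions: iPrMgCl, THF, 0 °C; then 1 M HCl, rt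
Reagents that add atoms: isopropylmagnesium chloride, CC(C)[Mg]Cl; water, O
Why: Stork–Danheiser enone synthesis: 1,2-addition of the Grignard reagent to the vinylogous ester followed by acid hydrolysis, with loss of ethanol and water, transposes the carbonyl group and gives the 3-substituted enone; no stereocentre is formed.

Step 2
Reactants: 3 3-isopropylcyclopent-2-en-1-one
Product: 4 diethoxy{[(3R)-3-isopropylcyclopent-1-en-1-yl]oxy}methylsilane
Conditions: CuCl (5 mol %), NaOtBu (5 mol %), (S)-p-tol-BINAP (5 mol %), (EtO)2MeSiH (1.2 equiv), toluene, 0 °C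
Reagents that add atoms: diethoxy(methyl)silane, CCO[SiH](C)OCC
Why: Ligand-controlled copper hydride conjugate reduction of a 3-alkylcyclopentenone (asymmetric 1,4-hydrosilylation): hydride is delivered to C3 on the face selected by the BINAP ligand, which sets the one stereocentre carried to the target, and the copper enolate is silylated by the monohydrosilane in the catalytic cycle, so each enone gives one enol silane with its double bond only between C1 and C2.

Step 3
Reactants: 4 diethoxy{[(3R)-3-isopropylcyclopent-1-en-1-yl]oxy}methylsilane
Product: 6 (2R,3R)-2-hydroxy-3-isopropylcyclopentan-1-one (trans), via silyloxy ketone 5 (not isolated)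
Conditions: mCPBA, NaHCO3, CH2Cl2, −20 °C; then 1 M HCl, THF, 0 °C
Reagents that add atoms: 3-chloroperoxybenzoic acid (mCPBA), O=C(OO)c1cccc(Cl)c1
Why: Rubottom oxidation: the buffered peracid epoxidises the enol silane anti to the neighbouring isopropyl group, silyl migration and acid hydrolysis give the trans α-hydroxy ketone with oxygen on the carbon next to the isopropyl centre, and this new carbinol centre is erased again in step 5.

Step 4
Reactants: 6 (2R,3R)-2-hydroxy-3-isopropylcyclopentan-1-one; 7 (triphenylphosphoranylidene)ketene
Product: 9 (6R,6aR)-6-isopropyl-4,5,6,6a-tetrahydro-2H-cyclopenta[b]furan-2-one, via phosphorus ylide ester 8 (not isolated)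
Conditions: toluene, 90 °C
Reagents that add atoms: none
Why: Bestmann butenolide synthesis: the hydroxyl group adds to the ketene ylide and the resulting stabilised ylide closes by intramolecular Wittig reaction on the adjacent ketone; no new stereocentre is formed and the isopropyl centre is not acidic.

Step 5
Reactants: 9 butenolide
Product: 11 (6R)-6-isopropyl-5,6-dihydro-4H-cyclopenta[b]furan, via lactol 10 (not isolated)
Conditions: iBu2AlH (DIBAL-H), CH2Cl2, −78 °C; then 1 M HCl, 0 °C
Reagents that add atoms: none
Why: Partial reduction of the butenolide to the lactol and acid-promoted loss of water aromatise the ring to the furan (standard butenolide-to-furan conversion); the ring-fusion CH is lost and the isopropyl centre is untouched.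

Step 6
Reactants: 11 (6R)-6-isopropyl-5,6-dihydro-4H-cyclopenta[b]furan; 12 acetaldehyde
Product: 14 1-[(6R)-6-isopropyl-5,6-dihydro-4H-cyclopenta[b]furan-2-yl]ethan-1-ol (both carbinol epimers), via 2-lithiofuran 13 (not isolated)
Conditions: n-BuLi, THF, −78 → 0 °C; MeCHO, −78 °C; then H2O
Reagents that add atoms: none
Why: α-Lithiation of the furan at its only free α position followed by organolithium addition to the aldehyde; the carbinol centre forms unselectively, which does not matter because it becomes sp2 in the ylide.

Step 7
Reactants: 14 furfuryl alcohol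
Product: 15 (7R)-7a-hydroxy-7-isopropyl-2-methyl-5,6,7,7a-tetrahydrocyclopenta[b]pyran-3(2H)-one (epimers at C2 and C7a)
Conditions: NBS, NaHCO3, THF/H2O, 0 °C
Reagents that add atoms: water, O
Why: Achmatowicz rearrangement: electrophilic bromine attacks the furan, water adds and the resulting cis-enedione is closed by the side-chain hydroxyl to the 6-hydroxypyran-3-one hemiketal; the buffer and low temperature limit ring-chain tautomerism, in which the isopropyl centre would be α to a ketone.

Step 8
Reactants: 15 hydroxypyranone
Product: 16 (7R)-7-isopropyl-2-methyl-3-oxo-2,3,5,6,7,7a-hexahydrocyclopenta[b]pyran-7a-yl acetate (epimers at C2 and C7a)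
Conditions: Ac2O, DMAP (cat.), pyridine, CH2Cl2, 0 °C
Reagents that add atoms: acetic anhydride, CC(=O)OC(C)=O
Why: DMAP-catalysed acylation of the tertiary hemiketal hydroxyl installs the anomeric leaving group; both anomers are usable because the anomeric carbon becomes sp2.

Step 9
Reactants: 16 acetoxypyranone; 17 tert-butyl acrylate
Product: 19 tert-butyl ester cycloadduct (oxygen bridge C3a–O–C6 on the β face; C7 ketone; C8=C8a; 3β-isopropyl; 6α-methyl; CO2tBu on C4 as both epimers), via oxidopyrylium ylide 18 (not isolated)
Conditions: tert-butyl acrylate (10 equiv), iPr2NEt, MeCN, 0 °C → rt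
Reagents that add atoms: none
Why: The amine removes the C6 proton and acetate leaves from C3a, giving the planar 3-oxidopyrylium ylide 18 (C3a and C6 become sp2, so every epimer of 16 converges), which adds the acrylate suprafacially across C3a and C6 in a concerted six-electron (5+2) cycloaddition; the closest known reaction type is the intermolecular oxidopyrylium–acrylate cycloaddition, of which an ylide alkylated at both termini lies at the edge of the scope. The seven-membered carbocycle is closed by this cycloaddition itself, C3a–C4 and C5–C6 forming in one step while the ring oxygen becomes the one-atom bridge. The isopropyl group on C3, directly beside the C3a terminus, screens its own face, so the alkene should bond anti to it; this leaves the bridging oxygen cis to isopropyl at C3a, and the configuration at C6 then follows from the bridge. The ester carbon is expected on C4, because the enolate-like terminus C6 bonds the acrylate CH2, as a mixture of C4 epimers; neither regio- nor endo/exo selectivity is needed, since all isomers give 22 after steps 10 and 11. The selectivities the step does need are facial selectivity and retention of the C3 centre: the isopropyl group secures the first, and excess acrylate, a hindered amine and low temperature are used so that cycloaddition outruns proton shift from C3 in the ylide.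

Step 10
Reactants: 19 tert-butyl ester cycloadduct
Product: 20 bridged enone C4-carboxylic acid (both C4 epimers)
Conditions: TFA/CH2Cl2 (1:4), 0 °C → rt
Reagents that add atoms: none
Why: Acidolysis of the tert-butyl ester (loss of isobutene through the tert-butyl cation) frees the acid while the ether bridge, the enone and the isopropyl centre are inert to TFA.

Step 11
Reactants: 20 bridged enone C4-carboxylic acid
Product: 22 oxygen-bridged enone (C3a–O–C6 bridge β; C7 ketone; C8=C8a; 3β-isopropyl; 6α-methyl; C4 and C5 are CH2), via thiohydroxamate ester 21 (not isolated)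
Conditions: 1-hydroxypyridine-2(1H)-thione, DCC, DMAP (cat.), CH2Cl2, 0 °C, dark; then t-BuSH, hν (tungsten lamp), rt
Reagents that add atoms: none
Why: Barton reductive decarboxylation: the thiohydroxamate ester fragments under light to CO2 and a secondary C4 radical that takes hydrogen from the thiol, a radical next to the C3a–O bond cannot expel the oxygen, and both C4 epimers (and any C5 regioisomer carried along) converge on one compound.

Step 12
Reactants: 22 oxygen-bridged enone
Product: 24 oxygen-bridged ketone with 8aβ-methyl (C3a–O–C6 bridge β; C7 ketone; 3β-isopropyl; 6α-methyl), via trimethylsilyl enol ether 23 (not isolated)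
Conditions: Me2CuLi (from MeLi and CuI), TMSCl, Et2O/THF, −78 → −30 °C; then 1 M HCl
Reagents that add atoms: lithium dimethylcuprate, [Li+].C[Cu-]C
Why: TMSCl-accelerated Gilman cuprate conjugate addition: the methyl group should enter C8a from the exo face of the bicycle, the face of the oxygen bridge and away from the C4–C5 bridge, which sets the quaternary centre with methyl cis to the C3a oxygen.

Step 13
Reactants: 24 oxygen-bridged methyl ketone
Product: 26 bis(triethylsilyl) compound (C6=C7 enol ether with OSiEt3 on C7; OSiEt3 on C3a β; 8aβ-methyl; 3β-isopropyl), via dilithium enolate alkoxide 25 (not isolated)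
Conditions: LiC10H8 (lithium naphthalenide, 2.2 equiv), THF, −78 °C; then Et3SiOTf (2.5 equiv), −78 → 0 °C
Reagents that add atoms: triethylsilyl trifluoromethanesulfonate, CC[Si](CC)(CC)OS(=O)(=O)C(F)(F)F
Why: Electron-transfer reductive cleavage of an α-alkoxy ketone (dissolving-metal type): the ketyl expels the C6–O bond, a second electron gives the C6=C7 lithium enolate regiospecifically together with the C3a alkoxide, and O-silylation of both in the same flask fixes the enol ether position and prevents transannular hemiketal formation; C6 becomes sp2.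

Step 14
Reactants: 26 bis(triethylsilyl) enol ether
Product: 28 6α-hydroxy-6β-methyl-7-ketone with C3a OSiEt3, via silyloxy epoxide 27 (not isolated)
Conditions: DMDO, acetone/CH2Cl2, −40 °C; then AcOH/THF/H2O, 0 °C
Reagents that add atoms: dimethyldioxirane, CC1(C)OO1
Why: Rubottom oxidation with dimethyldioxirane: the β face of the tetrasubstituted enol ether is screened by the C8a methyl and the C3a triethylsilyloxy group, so oxygen should be transferred to the α face, and mild hydrolysis of the silyloxy epoxide gives the 6α-hydroxy ketone with the C6 oxygen trans to the C3a oxygen.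

Step 15
Reactants: 28 α-hydroxy ketone
Product: 29 6α,7β-diol with C3a OSiEt3
Conditions: Me4NBH(OAc)3, MeCN/AcOH, −30 → −10 °C
Reagents that add atoms: none
Why: Hydroxyl-directed reduction with a triacetoxyborohydride (Evans–Saksena type): the C6 hydroxyl exchanges onto boron and delivers hydride to the α face of C7, which is also the face away from the C8a methyl, so the C7 hydroxyl should come out β, trans to the C6 hydroxyl.

Step 16
Reactants: 29 diol; 30 4-methoxybenzoyl chloride
Product: 31 7β-(4-methoxybenzoate) with free 6α-OH and C3a OSiEt3
Conditions: 4-MeOC6H4COCl, DMAP, pyridine, CH2Cl2, 0 °C → rt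
Reagents that add atoms: none
Why: DMAP-catalysed acylation by the acid chloride (nucleophilic catalysis) takes the only secondary hydroxyl; the tertiary C6 hydroxyl and the silyl ether do not react.

Step 17
Reactants: 31 silyl-protected ester
Product: 32 CNP0244624.1
Conditions: HF·pyridine, pyridine/THF, 0 °C → rt
Reagents that add atoms: none
Why: Fluoride-mediated cleavage of the silyl ether (Si–F bond formation) under pyridine-buffered conditions frees the C3a hydroxyl without ester migration or ionisation at the tertiary carbinols; no stereocentre is touched.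

**Compound list**

1 | 3-ethoxycyclopent-2-en-1-one | CCOC1=CC(=O)CC1 | starting material
2 | chloromagnesium 3-ethoxy-1-isopropylcyclopent-2-en-1-olate | CCOC1=CC(O[Mg]Cl)(C(C)C)CC1 | intermediate (not isolated)
3 | 3-isopropylcyclopent-2-en-1-one | CC(C)C1=CC(=O)CC1 | intermediate
4 | diethoxy{[(3R)-3-isopropylcyclopent-1-en-1-yl]oxy}methylsilane | CCO[Si](C)(OCC)OC1=C[C@@H](C(C)C)CC1 | intermediate
5 | (2R,3R)-2-{[diethoxy(methyl)silyl]oxy}-3-isopropylcyclopentan-1-one | O=C1[C@H](O[Si](C)(OCC)OCC)[C@@H](C(C)C)CC1 | intermediate (not isolated)
6 | (2R,3R)-2-hydroxy-3-isopropylcyclopentan-1-one | O=C1[C@H](O)[C@@H](C(C)C)CC1 | intermediate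
7 | (triphenylphosphoranylidene)ketene | O=C=C=P(c1ccccc1)(c1ccccc1)c1ccccc1 | starting material
8 | (1R,2R)-2-isopropyl-5-oxocyclopentyl (triphenylphosphoranylidene)acetate | O=C1[C@H](OC(=O)C=P(c2ccccc2)(c2ccccc2)c2ccccc2)[C@@H](C(C)C)CC1 | intermediate (not isolated)
9 | (6R,6aR)-6-isopropyl-4,5,6,6a-tetrahydro-2H-cyclopenta[b]furan-2-one | O=C1C=C2CC[C@H](C(C)C)[C@H]2O1 | intermediate
10 | (6R,6aR)-6-isopropyl-4,5,6,6a-tetrahydro-2H-cyclopenta[b]furan-2-ol | OC1C=C2CC[C@H](C(C)C)[C@H]2O1 | intermediate (not isolated)
11 | (6R)-6-isopropyl-5,6-dihydro-4H-cyclopenta[b]furan | CC(C)[C@H]1CCc2ccoc21 | intermediate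
12 | acetaldehyde | CC=O | starting material
13 | [(6R)-6-isopropyl-5,6-dihydro-4H-cyclopenta[b]furan-2-yl]lithium | [Li]c1cc2CC[C@H](C(C)C)c2o1 | intermediate (not isolated)
14 | 1-[(6R)-6-isopropyl-5,6-dihydro-4H-cyclopenta[b]furan-2-yl]ethan-1-ol (carbinol epimers) | CC(O)c1cc2CC[C@H](C(C)C)c2o1 | intermediate
15 | (7R)-7a-hydroxy-7-isopropyl-2-methyl-5,6,7,7a-tetrahydrocyclopenta[b]pyran-3(2H)-one (C2 and C7a epimers) | CC1OC2(O)[C@@H](C(C)C)CCC2=CC1=O | intermediate
16 | (7R)-7-isopropyl-2-methyl-3-oxo-2,3,5,6,7,7a-hexahydrocyclopenta[b]pyran-7a-yl acetate (C2 and C7a epimers) | CC1OC2(OC(C)=O)[C@@H](C(C)C)CCC2=CC1=O | intermediate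
17 | tert-butyl acrylate | C=CC(=O)OC(C)(C)C | starting material
18 | cyclopentane-fused 3-oxidopyrylium ylide (C3 isopropyl, C6 methyl) | Cc1[o+]c2[C@@H](C(C)C)CCc2cc1[O-] | intermediate (not isolated)
19 | tert-butyl ester cycloadduct: β oxygen bridge C3a–O–C6, C7 ketone, C8=C8a, 3β-isopropyl, 6α-methyl, CO2tBu at C4 (C4 epimers) | O=C1C=C2CC[C@H](C(C)C)[C@@]2(O3)C(C(=O)OC(C)(C)C)C[C@@]13C | intermediate
20 | corresponding C4 carboxylic acid (C4 epimers) | O=C1C=C2CC[C@H](C(C)C)[C@@]2(O3)C(C(=O)O)C[C@@]13C | intermediate
21 | 2-thioxopyridin-1(2H)-yl ester of 20 | O=C1C=C2CC[C@H](C(C)C)[C@@]2(O3)C(C(=O)ON4C=CC=CC4=S)C[C@@]13C | intermediate (not isolated)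
22 | oxygen-bridged enone: β bridge C3a–O–C6, C7 ketone, C8=C8a, 3β-isopropyl, 6α-methyl | O=C1C=C2CC[C@H](C(C)C)[C@@]2(O3)CC[C@@]13C | intermediate
23 | C7 trimethylsilyl enol ether (C7=C8) of 24 | C[Si](C)(C)OC1=C[C@@]2(C)CC[C@H](C(C)C)[C@@]2(O3)CC[C@@]13C | intermediate (not isolated)
24 | oxygen-bridged ketone: β bridge C3a–O–C6, C7 ketone, 8aβ-methyl, 3β-isopropyl, 6α-methyl | O=C1C[C@@]2(C)CC[C@H](C(C)C)[C@@]2(O3)CC[C@@]13C | intermediate
25 | dilithium C6=C7 enolate C3a alkoxide | [Li+].[Li+].CC1=C([O-])C[C@@]2(C)CC[C@H](C(C)C)[C@@]2([O-])CC1 | intermediate (not isolated)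
26 | bis(triethylsilyl) compound: C6=C7 enol ether (C7 OSiEt3), C3a β-OSiEt3, 8aβ-methyl, 3β-isopropyl | CC1=C(O[Si](CC)(CC)CC)C[C@@]2(C)CC[C@H](C(C)C)[C@@]2(O[Si](CC)(CC)CC)CC1 | intermediate
27 | 6α,7α-epoxide of 26 | CC[Si](CC)(CC)O[C@]12C[C@@]3(C)CC[C@H](C(C)C)[C@@]3(O[Si](CC)(CC)CC)CC[C@@]1(C)O2 | intermediate (not isolated)
28 | 6α-hydroxy-6β-methyl-7-ketone with C3a β-OSiEt3 | O=C1C[C@@]2(C)CC[C@H](C(C)C)[C@@]2(O[Si](CC)(CC)CC)CC[C@@]1(C)O | intermediate
29 | 6α,7β-diol with C3a β-OSiEt3 | O[C@@H]1C[C@@]2(C)CC[C@H](C(C)C)[C@@]2(O[Si](CC)(CC)CC)CC[C@@]1(C)O | intermediate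
30 | 4-methoxybenzoyl chloride | COc1ccc(C(=O)Cl)cc1 | starting material
31 | 7β-(4-methoxybenzoate) with 6α-OH and C3a β-OSiEt3 | COc1ccc(C(=O)O[C@@H]2C[C@@]3(C)CC[C@H](C(C)C)[C@@]3(O[Si](CC)(CC)CC)CC[C@@]2(C)O)cc1 | intermediate
32 | CNP0244624.1 | COc1ccc(C(=O)O[C@@H]2C[C@@]3(C)CC[C@H](C(C)C)[C@@]3(O)CC[C@@]2(C)O)cc1 | target

**Step count and risks**

Total step count: 17. Longest linear sequence: 17 steps (compound 1 to compound 32).

The three steps most likely to fail, each with its fallback:

First risk, step 9, the key cycloaddition. The hindered ylide may be trapped by the acrylate more slowly than it shifts a proton from C3 to C6 (which would erase the only controlling centre) or dimerises, and facial discrimination at C3a may be incomplete. The fallback uses a smaller, more electrophilic partner and an organometallic excision in place of the radical one. It sets out from 16: acrolein and iPr2NEt in MeCN at 0 °C should give, by the same (5+2) addition, the C4-formyl cycloadduct F1 as a mixture of C4 epimers. Stoichiometric RhCl(PPh3)3 in toluene at 110 °C (Tsuji–Wilkinson decarbonylation, which passes through no carbanion) should then remove the formyl group of F1 as rhodium-bound CO. The fallback comes back to the route at 22.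

Second risk, step 12, the methyl group at C8a. Methyl transfer to a fully substituted β-carbon next to the quaternary C3a may stall, or 1,2-addition may compete. The fallback sets out from 22: dimethylsulfoxonium methylide (Me3S(O)I, NaH, DMSO, rt; Corey–Chaykovsky cyclopropanation) delivers a small carbon nucleophile to C8a from the same exo face and should close the C8–C8a cyclopropyl ketone F2. Hydrogenolysis of F2 over Pd/C (H2, EtOAc) should cleave the C8–CH2 bond, the less substituted cyclopropane bond and the one that overlaps the carbonyl π system, leaving the methyl group on C8a. The fallback comes back to the route at 24.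

Third risk, step 14, the C6 hydroxylation. Oxygen may be transferred to the β face of the enol ether instead of the α face (poor or inverted facial selectivity). The fallback turns a β-face preference to advantage and sets out from 26.
- MeLi in THF at 0 °C frees the lithium enolate, and PhNTf2 should convert it into the C7 enol triflate F3.
- Pd(OAc)2, PPh3, HCO2H and Bu3N in DMF at 60 °C should reduce the triflate to the C6=C7 alkene F4.
- mCPBA should then add from the β face to give the 6β,7β-epoxide F5.
- Acid-catalysed hydrolysis (cat. HClO4, THF/H2O, 0 °C) should open the epoxide at the tertiary C6 with inversion, so water enters from the α face and the C7 oxygen stays β.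

The fallback comes back to the route at diol 29, and step 15 is then not needed.

Further compounds

F1 | step 9 | C4-formyl cycloadduct: β oxygen bridge C3a–O–C6, C7 ketone, C8=C8a, 3β-isopropyl, 6α-methyl, CHO at C4 (C4 epimers) | O=C1C=C2CC[C@H](C(C)C)[C@@]2(O3)C(C=O)C[C@@]13C
F2 | step 12 | C8–C8a cyclopropyl ketone of the bridged system (CH2 on the exo, β face) | O=C1[C@@H]2C[C@@]23CC[C@H](C(C)C)[C@@]3(O4)CC[C@@]14C
F3 | step 14 | C7 enol triflate (C6=C7) with C3a β-OSiEt3 | CC1=C(OS(=O)(=O)C(F)(F)F)C[C@@]2(C)CC[C@H](C(C)C)[C@@]2(O[Si](CC)(CC)CC)CC1
F4 | step 14 | C6=C7 alkene with C3a β-OSiEt3 | CC1=CC[C@@]2(C)CC[C@H](C(C)C)[C@@]2(O[Si](CC)(CC)CC)CC1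
F5 | step 14 | 6β,7β-epoxide with C3a β-OSiEt3 | O1[C@@H]2C[C@@]3(C)CC[C@H](C(C)C)[C@@]3(O[Si](CC)(CC)CC)CC[C@]12C
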